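**Strategy.** Ring E carries the bridging oxygen on C1, hydrogens on C2 and C6, and three neighbouring oxygens on C3, C4 and C5. This pattern is cut into a three-carbon dinucleophile (C2–C1–C6, a 3-aryloxyglutaconate whose aryl group is the fully methylated ring A–B–C–D tetramer) and a three-carbon dielectrophile (C3–C4–C5, methoxymalonyl dichloride). One double C-acylation forms C2–C3 and C5–C6 and delivers ring E already aromatic, with the two esters on C2 and C6 as removable activators. The tetramer phenol is assembled by three copper-catalysed ether couplings with one bromide building block. Saponification, decarboxylation and global demethylation finish the synthesis.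

Key step: step 11

**Remarks.**
- The target has no stereocentre.
- ArO stands for the nonamethylated ring A–B–C–D oxy group, 2,6-dimethoxy-4-{2,6-dimethoxy-4-[2,6-dimethoxy-4-(2,4,6-trimethoxyphenoxy)phenoxy]phenoxy}phenoxy.
- Assumption: compounds 1, 3, 10 and 12 are taken as catalogue compounds. Allene 10 is used as the racemate, since its axial chirality vanishes in 11.
- Compound 11 is drawn as the E isomer expected under thermodynamic control. The Z isomer would serve equally, because the geometry is lost in the dienolate.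
- The glutaconate is kept as the dimethyl ester. The allene is then a purchasable compound, and alkaline hydrolysis with decarboxylation of phloroglucinol-type carboxylates is long established.

**Route**

Step 1
Reactants: 1 4-bromo-2,6-dimethoxyphenol
Product: 2 2-(benzyloxy)-5-bromo-1,3-dimethoxybenzene
Conditions: BnBr, K2CO3, DMF, rt
Reagents that add atoms: benzyl bromide, BrCc1ccccc1
Why: Williamson ether synthesis, in which the phenoxide displaces bromide from the benzylic carbon, masks the phenol so that 2 can act only as the aryl halide partner later.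

Step 2
Reactants: 3 2,4,6-trimethoxyphenol; 2 2-(benzyloxy)-5-bromo-1,3-dimethoxybenzene
Product: 4 2-(benzyloxy)-1,3-dimethoxy-5-(2,4,6-trimethoxyphenoxy)benzene
Conditions: CuI (10 mol %), picolinic acid (20 mol %), K3PO4, DMSO, 90 °C, Ar
Reagents that add atoms: none
Why: Ullmann-type copper-catalysed C–O coupling with a picolinic acid ligand tolerates doubly ortho-substituted phenols, and the bromide of 2 has two free ortho positions, so the hindrance sits on one partner only.

Step 3
Reactants: 4 2-(benzyloxy)-1,3-dimethoxy-5-(2,4,6-trimethoxyphenoxy)benzene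
Product: 5 2,6-dimethoxy-4-(2,4,6-trimethoxyphenoxy)phenol
Conditions: H2 (1 atm), Pd/C (10 wt %), EtOAc/MeOH, rt
Reagents that add atoms: none
Why: Catalytic hydrogenolysis cleaves the benzyl aryl ether alone, since methyl ethers and the diaryl ether are inert, and frees the single hydroxyl needed for the next coupling.

Step 4
Reactants: 5 2,6-dimethoxy-4-(2,4,6-trimethoxyphenoxy)phenol; 2 2-(benzyloxy)-5-bromo-1,3-dimethoxybenzene
Product: 6 2-(benzyloxy)-5-[2,6-dimethoxy-4-(2,4,6-trimethoxyphenoxy)phenoxy]-1,3-dimethoxybenzene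
Conditions: 2 (1.3 equiv), CuI (10 mol %), picolinic acid (20 mol %), K3PO4, DMSO, 90 °C, Ar
Reagents that add atoms: none
Why: This is the same Ullmann-type coupling as step 2, because phenol 5 presents the identical 2,6-dimethoxyphenol terminus to the same unhindered bromide.

Step 5
Reactants: 6 2-(benzyloxy)-5-[2,6-dimethoxy-4-(2,4,6-trimethoxyphenoxy)phenoxy]-1,3-dimethoxybenzene
Product: 7 4-[2,6-dimethoxy-4-(2,4,6-trimethoxyphenoxy)phenoxy]-2,6-dimethoxyphenol
Conditions: H2 (1 atm), Pd/C (10 wt %), EtOAc/MeOH, rt
Reagents that add atoms: none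
Why: Hydrogenolysis of the benzyl ether proceeds as in step 3 and leaves every other ether untouched.

Step 6
Reactants: 7 4-[2,6-dimethoxy-4-(2,4,6-trimethoxyphenoxy)phenoxy]-2,6-dimethoxyphenol; 2 2-(benzyloxy)-5-bromo-1,3-dimethoxybenzene
Product: 8 2-(benzyloxy)-5-{2,6-dimethoxy-4-[2,6-dimethoxy-4-(2,4,6-trimethoxyphenoxy)phenoxy]phenoxy}-1,3-dimethoxybenzene
Conditions: 2 (1.3 equiv), CuI (10 mol %), picolinic acid (20 mol %), K3PO4, DMSO, 90 °C, Ar
Reagents that add atoms: none
Why: A third Ullmann-type C–O coupling of the same kind installs ring D, the reacting phenol terminus being unchanged from steps 2 and 4.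

Step 7
Reactants: 8 2-(benzyloxy)-5-{2,6-dimethoxy-4-[2,6-dimethoxy-4-(2,4,6-trimethoxyphenoxy)phenoxy]phenoxy}-1,3-dimethoxybenzene
Product: 9 4-{2,6-dimethoxy-4-[2,6-dimethoxy-4-(2,4,6-trimethoxyphenoxy)phenoxy]phenoxy}-2,6-dimethoxyphenol (ArOH)
Conditions: H2 (1 atm), Pd/C (10 wt %), EtOAc/THF, rt
Reagents that add atoms: none
Why: Benzyl ether hydrogenolysis releases the ring D phenol whose oxygen becomes the bridge to ring E.

Step 8
Reactants: 9 ArOH (ring A–B–C–D phenol); 10 dimethyl penta-2,3-dienedioate
Product: 11 dimethyl (E)-3-(ArO)pent-2-enedioate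
Conditions: 10 (1.2 equiv), K2CO3 (0.2 equiv), MeCN, 0 °C to rt
Reagents that add atoms: none
Why: Base-catalysed oxa-Michael addition of the phenoxide to the central allene carbon is a known route to 3-aryloxyglutaconates; the delocalised anion is protonated by further phenol, the E alkene is the expected thermodynamic isomer, and no stereocentre arises.

Step 9
Reactants: 12 dimethyl methoxymalonate
Product: 13 methoxymalonic acid
Conditions: NaOH (2.2 equiv), H2O/MeOH, rt; then HCl, 0 °C, EtOAc extraction
Reagents that add atoms: sodium hydroxide, [Na+].[OH-]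
Why: Saponification of an unhindered diester at room temperature, followed by cold acidification, should give the diacid without decarboxylation.

Step 10
Reactants: 13 methoxymalonic acid
Product: 14 methoxymalonyl dichloride
Conditions: (COCl)2 (2.5 equiv), DMF (cat.), CH2Cl2, 0 °C to rt; concentrated and used at once
Reagents that add atoms: oxalyl chloride, ClC(=O)C(Cl)=O
Why: Acid chloride formation with oxalyl chloride under Vilsmeier-type DMF catalysis is the usual way to substituted malonyl dichlorides, and immediate use avoids thermal loss of HCl.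

Step 11
Reactants: 11 dimethyl (E)-3-(ArO)pent-2-enedioate; 14 methoxymalonyl dichloride
Product: 18 dimethyl 2-(ArO)-4,6-dihydroxy-5-methoxybenzene-1,3-dicarboxylate, via chloromagnesium dienolate 15 (not isolated), via open-chain acyl chloride 16 (not isolated), via diketo tautomer 17 (not isolated)
Conditions: MgCl2 (2.5 equiv), Et3N (5 equiv), MeCN/CH2Cl2, 0 °C; 14 (1.2 equiv) added slowly at high dilution, 0 °C to rt; then 1 M HCl
Reagents that add atoms: none
Why: Proposed new method: soft enolisation (MgCl2, Et3N) should turn 11 into the delocalised chloromagnesium dienolate 15, whose two ester-bearing termini are equivalent; one terminus attacks an acid chloride carbon of 14 to give 16, the now doubly activated CH is enolised again, the remote terminus attacks the second acid chloride and expels chloride, and dione 17 tautomerises twice to the benzene ring. The closest known reactions are the magnesium-mediated C-acylation of malonates by acid chlorides and the [3+3] cyclocondensations of 3-oxoglutarates or 1,3-bis(silyloxy)dienes with malonyl dichlorides, along with the long-known self-condensation of malonate to a phloroglucinol tricarboxylate; a 3-aryloxyglutaconate has not served as the carbon dinucleophile. Ring E closes in a 6-exo-trig acylation (an enolate carbon attacks an acyl carbon whose C=O lies outside the new ring). No stereocentre is created, and because both partners are symmetric about the C1–C4 axis of ring E only one constitution is possible. The step needs acylation at carbon and not at oxygen, and ring closure in preference to chain growth: the oxygen on C1 is already an aryl ether, so the pyranone-forming O-acylation open to a 3-oxoglutarate is excluded, magnesium chelation of the beta-keto ester formed first ties up its oxygens, slow addition at high dilution favours the intramolecular second acylation, and irreversible aromatisation to a chelated magnesium bis-phenoxide pulls reversibly O-acylated material through.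

Step 12
Reactants: 18 dimethyl 2-(ArO)-4,6-dihydroxy-5-methoxybenzene-1,3-dicarboxylate
Product: 20 5-(ArO)-2-methoxybenzene-1,3-diol, via diacid 19 (not isolated)
Conditions: KOH (excess), H2O/MeOH, reflux, Ar; then HCl to pH 1–2, 50 °C
Reagents that add atoms: none
Why: Alkaline ester hydrolysis gives a diacid in which each carboxyl is ortho and para to hydroxyl groups (a phloroglucinolcarboxylic-type acid), a class that loses CO2 by ipso protonation on gentle warming in acid.

Step 13
Reactants: 20 5-(ArO)-2-methoxybenzene-1,3-diol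
Product: 21 5-[2,6-dihydroxy-4-[2,6-dihydroxy-4-[2,6-dihydroxy-4-(2,4,6-trihydroxyphenoxy)phenoxy]phenoxy]phenoxy]benzene-1,2,3-triol (target)
Conditions: BBr3 (20 equiv), CH2Cl2, −78 °C to rt; ice-water quench at 0 °C, Ar
Reagents that add atoms: none
Why: Lewis acid ether cleavage with BBr3 converts each of the ten aryl methyl ethers into an aryloxyborane and bromomethane while the four diaryl ethers are inert, and cold hydrolysis should release the twelve phenols.

**Compound list**

1 | 4-bromo-2,6-dimethoxyphenol | COc1cc(Br)cc(OC)c1O | starting material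
2 | 2-(benzyloxy)-5-bromo-1,3-dimethoxybenzene | COc1cc(Br)cc(OC)c1OCc1ccccc1 | intermediate
3 | 2,4,6-trimethoxyphenol | COc1cc(OC)c(O)c(OC)c1 | starting material
4 | 2-(benzyloxy)-1,3-dimethoxy-5-(2,4,6-trimethoxyphenoxy)benzene | COc1cc(OC)c(Oc2cc(OC)c(OCc3ccccc3)c(OC)c2)c(OC)c1 | intermediate
5 | 2,6-dimethoxy-4-(2,4,6-trimethoxyphenoxy)phenol | COc1cc(OC)c(Oc2cc(OC)c(O)c(OC)c2)c(OC)c1 | intermediate
6 | 2-(benzyloxy)-5-[2,6-dimethoxy-4-(2,4,6-trimethoxyphenoxy)phenoxy]-1,3-dimethoxybenzene | COc1cc(OC)c(Oc2cc(OC)c(Oc3cc(OC)c(OCc4ccccc4)c(OC)c3)c(OC)c2)c(OC)c1 | intermediate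
7 | 4-[2,6-dimethoxy-4-(2,4,6-trimethoxyphenoxy)phenoxy]-2,6-dimethoxyphenol | COc1cc(OC)c(Oc2cc(OC)c(Oc3cc(OC)c(O)c(OC)c3)c(OC)c2)c(OC)c1 | intermediate
8 | 2-(benzyloxy)-5-{2,6-dimethoxy-4-[2,6-dimethoxy-4-(2,4,6-trimethoxyphenoxy)phenoxy]phenoxy}-1,3-dimethoxybenzene | COc1cc(OC)c(Oc2cc(OC)c(Oc3cc(OC)c(Oc4cc(OC)c(OCc5ccccc5)c(OC)c4)c(OC)c3)c(OC)c2)c(OC)c1 | intermediate
9 | 4-{2,6-dimethoxy-4-[2,6-dimethoxy-4-(2,4,6-trimethoxyphenoxy)phenoxy]phenoxy}-2,6-dimethoxyphenol (ArOH) | COc1cc(OC)c(Oc2cc(OC)c(Oc3cc(OC)c(Oc4cc(OC)c(O)c(OC)c4)c(OC)c3)c(OC)c2)c(OC)c1 | intermediate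
10 | dimethyl penta-2,3-dienedioate (racemic) | COC(=O)C=C=CC(=O)OC | starting material
11 | dimethyl (E)-3-(ArO)pent-2-enedioate | COc1cc(OC)c(Oc2cc(OC)c(Oc3cc(OC)c(Oc4cc(OC)c(O/C(=C/C(=O)OC)CC(=O)OC)c(OC)c4)c(OC)c3)c(OC)c2)c(OC)c1 | intermediate
12 | dimethyl methoxymalonate | COC(C(=O)OC)C(=O)OC | starting material
13 | methoxymalonic acid | COC(C(=O)O)C(=O)O | intermediate
14 | methoxymalonyl dichloride | COC(C(=O)Cl)C(=O)Cl | intermediate
15 | chloromagnesium dienolate of 11 (geometry undefined) | COc1cc(OC)c(Oc2cc(OC)c(Oc3cc(OC)c(Oc4cc(OC)c(OC(=CC(=O)OC)C=C(OC)O[Mg]Cl)c(OC)c4)c(OC)c3)c(OC)c2)c(OC)c1 | intermediate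
16 | dimethyl 3-(ArO)-4-(3-chloro-2-methoxy-3-oxopropanoyl)pent-2-enedioate (configuration undefined, epimerisable) | COc1cc(OC)c(Oc2cc(OC)c(Oc3cc(OC)c(Oc4cc(OC)c(OC(=CC(=O)OC)C(C(=O)OC)C(=O)C(OC)C(Cl)=O)c(OC)c4)c(OC)c3)c(OC)c2)c(OC)c1 | intermediate
17 | dimethyl 2-(ArO)-5-methoxy-4,6-dioxocyclohex-2-ene-1,3-dicarboxylate (configuration undefined, epimerisable) | COc1cc(OC)c(Oc2cc(OC)c(Oc3cc(OC)c(Oc4cc(OC)c(OC5=C(C(=O)OC)C(=O)C(OC)C(=O)C5C(=O)OC)c(OC)c4)c(OC)c3)c(OC)c2)c(OC)c1 | intermediate
18 | dimethyl 2-(ArO)-4,6-dihydroxy-5-methoxybenzene-1,3-dicarboxylate | COc1cc(OC)c(Oc2cc(OC)c(Oc3cc(OC)c(Oc4cc(OC)c(Oc5c(C(=O)OC)c(O)c(OC)c(O)c5C(=O)OC)c(OC)c4)c(OC)c3)c(OC)c2)c(OC)c1 | intermediate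
19 | 2-(ArO)-4,6-dihydroxy-5-methoxybenzene-1,3-dicarboxylic acid | COc1cc(OC)c(Oc2cc(OC)c(Oc3cc(OC)c(Oc4cc(OC)c(Oc5c(C(=O)O)c(O)c(OC)c(O)c5C(=O)O)c(OC)c4)c(OC)c3)c(OC)c2)c(OC)c1 | intermediate
20 | 5-(ArO)-2-methoxybenzene-1,3-diol | COc1cc(OC)c(Oc2cc(OC)c(Oc3cc(OC)c(Oc4cc(OC)c(Oc5cc(O)c(OC)c(O)c5)c(OC)c4)c(OC)c3)c(OC)c2)c(OC)c1 | intermediate
21 | 5-[2,6-dihydroxy-4-[2,6-dihydroxy-4-[2,6-dihydroxy-4-(2,4,6-trihydroxyphenoxy)phenoxy]phenoxy]phenoxy]benzene-1,2,3-triol | Oc1cc(O)c(Oc2cc(O)c(Oc3cc(O)c(Oc4cc(O)c(Oc5cc(O)c(O)c(O)c5)c(O)c4)c(O)c3)c(O)c2)c(O)c1 | target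

**Step count and risks**

Total step count: 13, of which steps 9 and 10 are a two-step side branch to 14.
Longest linear sequence: 11 steps (steps 1 to 8, then 11, 12 and 13).

Steps most likely to fail:

1. Step 11 (new method). Acylation at an ester enolate oxygen, or acylation of a second dienolate molecule, may outrun the ring-forming second C-acylation. Dichloride 14 may also lose HCl to a ketene that oligomerises before it is captured. Either process would give enol esters and chain products in place of ring E. The fallback uses only known chemistry and buys ring E ready-made. It sets out from phenol 9, which would be coupled under the CuI/picolinic acid/K3PO4 conditions of steps 2, 4 and 6 with commercial 5-bromo-1,2,3-trimethoxybenzene (COc1cc(Br)cc(OC)c1OC). This should give the undecamethyl ether 1,2,3-trimethoxy-5-(ArO)benzene F1. Cleavage of its eleven methyl ethers with BBr3 in CH2Cl2, as in step 13, comes back to the route at target 21.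

2. Step 6 (the same concern applies to steps 2 and 4). Oxidative addition into the electron-rich bromide and ligand exchange with the doubly ortho-substituted phenoxide may be slow. Copper-mediated oxidation of the electron-rich phenoxide by traces of oxygen, or hydrodebromination of 2, could then dominate. The fallback replaces the copper coupling by nucleophilic aromatic substitution on an activated ring. It sets out from phenol 7, which would be heated with 4-fluoro-2,6-dimethoxybenzaldehyde (COc1cc(F)cc(OC)c1C=O) and K2CO3 in DMSO. The para-formyl group activates the fluoride, and the product should be 2,6-dimethoxy-4-{2,6-dimethoxy-4-[2,6-dimethoxy-4-(2,4,6-trimethoxyphenoxy)phenoxy]phenoxy}benzaldehyde F2. Baeyer–Villiger (Dakin-type) oxidation with mCPBA in CH2Cl2 should give the aryl formate 2,6-dimethoxy-4-{2,6-dimethoxy-4-[2,6-dimethoxy-4-(2,4,6-trimethoxyphenoxy)phenoxy]phenoxy}phenyl formate F3. Methanolysis with K2CO3 in MeOH comes back to the route at phenol 9.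

3. Step 12. Saponification may stall, because each ester carbonyl is flanked by two ortho substituents and is deactivated by the neighbouring phenoxide donors. Prolonged heating in alkali then invites degradation of the electron-rich rings. The fallback breaks the unhindered O–CH3 bond of each ester instead of attacking the acyl carbon. It sets out from 18, which would be heated with LiI in pyridine at reflux (SN2 demethylation of the esters) to give the dicarboxylate. Acidification gives diacid 19, which should decarboxylate on warming and come back to the route at 20. No new compound is made (entry F0).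

**Further compounds**

F1 | step 11 | 1,2,3-trimethoxy-5-(ArO)benzene | COc1cc(OC)c(Oc2cc(OC)c(Oc3cc(OC)c(Oc4cc(OC)c(Oc5cc(OC)c(OC)c(OC)c5)c(OC)c4)c(OC)c3)c(OC)c2)c(OC)c1
F2 | step 6 | 2,6-dimethoxy-4-{2,6-dimethoxy-4-[2,6-dimethoxy-4-(2,4,6-trimethoxyphenoxy)phenoxy]phenoxy}benzaldehyde | COc1cc(OC)c(Oc2cc(OC)c(Oc3cc(OC)c(Oc4cc(OC)c(C=O)c(OC)c4)c(OC)c3)c(OC)c2)c(OC)c1
F3 | step 6 | 2,6-dimethoxy-4-{2,6-dimethoxy-4-[2,6-dimethoxy-4-(2,4,6-trimethoxyphenoxy)phenoxy]phenoxy}phenyl formate | COc1cc(OC)c(Oc2cc(OC)c(Oc3cc(OC)c(Oc4cc(OC)c(OC=O)c(OC)c4)c(OC)c3)c(OC)c2)c(OC)c1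
F0 | step 12 | none | none
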